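The rate constants are hidden, so read one lumped constant from the readings.

| flask | starting material | partner | remark | time |
|---|---|---|---|---|
| spring | 5 mM | 0.59 equiv | run made earlier |  |
| midnight | 5 mM | 4.7 equiv | run made earlier |  |
| Monday's | 5.0 mM | 4.00 equiv |  | 25 min |
| Thursday's | 5.0 mM | 0.500 equiv |  | 25 min |
| Sunday's | 5.0 mM | 1.20 equiv |  | 25 min |

1. which of these holds the largest part of the starting material at the end of Monday's (starting material / single product / bis adduct / other mono adduct)
2. which of these holds the largest part of the starting material at the end of Thursday's (starting material / single product / bis adduct / other mono adduct)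
3. which of these holds the largest part of the starting material at the end of Sunday's (starting material / single product / bis adduct / other mono adduct)
4. bis adduct at the end of Sunday's, in percent of the starting material charged

- a reading or a percentage of single product counts all its forms, free or not

| run | time / min | bis adduct / % | single product / % |
|---|---|---|---|
| spring | 4.00 | 3.6 | 32.5 |
| spring | 8.00 | 3.9 | 39.1 |
| spring | 12.0 | 4.1 | 42.8 |
| spring | 15.0 | 4.5 | 42.9 |
| spring | 20.0 | 3.6 | 42.7 |
| spring | 25.0 | 4.0 | 44.7 |
| midnight | 4.00 | 21.8 | 68.6 |
| midnight | 8.00 | 28.7 | 54.1 |
| midnight | 12.0 | 34.7 | 38.7 |
| midnight | 15.0 | 40.2 | 29.4 |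
| midnight | 20.0 | 48.5 | 12.3 |
| midnight | 25.0 | 54.5 | 0.6 |

(scatter of a reading: 0.5 percentage points)

Read the single product column of the midnight run. Each reading scatters by 0.5 percentage points. From 4.00 min to 12.0 min it falls 0.0374 min⁻¹ of the charge. From 12.0 min to 20.0 min it falls 0.0330 min⁻¹. The line is nearly straight, so freeze free c(single product) and treat the loss as pseudo-first-order in partner.

Take the whole stretch in the midnight run: the reading is 0.0352 min⁻¹. Now count partner at the middle row. Assume starting material and other mono adduct stand at zero. Charge one partner per starting material and one more for each part of the charge that no longer stands as single product. That leaves 3.09 equivalents. Divide the two and keep 0.0114 min⁻¹, the drain constant: fall of single product, as a fraction of the charge, per equivalent of partner left.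

Extrapolate the midnight line back to zero time. The line stands there at a reckoned 82.7% single product. Give Monday's the same start and the same drain constant, and let partner fall as single product falls. My reckoning then leaves 12.6% single product in Monday's at the end.

The forecast answers bis adduct for Monday's, starting material for Thursday's, single product for Sunday's, and 14% bis adduct for Sunday's. Its ground for the straight line is “a saturated reservoir with only a small free fraction reacting”.

    starting material + partner → single product (k = 1.10 L mol⁻¹ s⁻¹)
    starting material + partner → other mono adduct (k = 0.150 L mol⁻¹ s⁻¹)
    partner + single product → bis adduct (k = 1.30 L mol⁻¹ s⁻¹)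
    partner + other mono adduct → bis adduct (k = 2.80 L mol⁻¹ s⁻¹)
    crystals ⇌ single product, rate k5*(cs5 - [single product]) while solid is left; crystals form when [single product] > cs5 (solubility = 0.0720 mM, k = 1.70 s⁻¹)
    partner + single product → over-reaction product (k = 1.40 L mol⁻¹ s⁻¹)

Sunday's ends at 14.4% bis adduct. The choices come out as bis adduct for Monday's, starting material for Thursday's and single product for Sunday's. In Sunday's, crystals hold 71.5% of the 72.9% single product at 25.0 min. Monday's holds 13.9% single product against the reckoned 12.6%. Put the same line start and the drain constant on the neighbour of Sunday's charged with 3.00 equiv: they give 37.4% single product, and that flask holds 38.6%.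

(The earlier runs and the new flask were computed for an exercise.)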